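Remark on the chemistry: lignan locants are used throughout (C7, C7′ = benzylic OCH; C8, C8′ = ring-fusion CH; C9 on C8 and C9′ on C8′ = OCH2; ring 1 = C7–O1–C9′–C8′–C8; ring 2 = C7′–O2–C9–C8–C8′; ring A on C7, ring B on C7′). The target is read as the (7R,7′R,8S,8′S) isomer, the mono-prenyl ether of the levorotatory pinoresinol series.

## The problem

The target is a 2,6-diaryl-3,7-dioxabicyclo[3.3.0]octane. Two tetrahydrofuran rings share the C8–C8′ bond in a cis fusion, and each carries a guaiacyl-type aryl group on its benzylic carbon, on the convex face. Four contiguous stereocentres must be set as one enantiomer. The cis fusion follows once the second ring is closed onto the first, and C8 can be corrected as long as C9 is a carbonyl carbon. The real tasks are therefore the absolute configuration at C7, C7′ and C8′ and the trans relation of each aryl group to the neighbouring ring. C7 can control C8′ if both sit on one ring in a chair-like transition state, while C7′ can be brought in preformed. Both benzylic C–O bonds are para to an oxygen substituent and ionise under acid with loss of configuration; the prenyl ether is a trisubstituted alkene that tolerates neither Lewis acids nor ruthenium carbenes. The skeleton is C2-symmetric and the two phenols are homotopic, yet only one is to be prenylated, so the rings must be told apart before the end. The enabling feature is ring 1: a 2-aryltetrahydrofuran whose C9′ is an unsubstituted OCH2 carbon at the oxidation level of formaldehyde and whose C8 carries the one-carbon branch C9. A 3-formyltetrahydrofuran of this pattern is what a Prins closure of a formaldehyde-derived oxocarbenium ion on O1, followed by a pinacol-type shift of C7, delivers.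

## Retrosynthesis

**Phenol end game (25 back to 21).** Target 25 is traced to tosylate 24 (O–S bond on ring A), then to phenol 22 plus prenyl bromide 23 (O–C bond on ring B), then to the tosylate pivalate 21. The prenyl group has to come last because its alkene would not survive the Lewis acids and the carbene catalyst used earlier. Freeing both phenols and alkylating once was set aside: the hydroxyls are homotopic and would give a statistical mixture. Two different electron-poor O-substituents cost one step more and make the order unambiguous. The forward steps must cleave an aryl pivalate beside an aryl tosylate, alkylate a single phenoxide, and hydrolyse a sulfonate in a molecule with no base-sensitive site.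

**Ring 2 (21 back to 17).** Ring 2 is opened at C9: removing the C9–H hydride gives lactol 20, and cutting O2–C9 gives the silyl-protected hydroxy aldehyde 17. The neighbouring cut, O2–C7′ through a benzylic cation, is shorter on paper but hands C7′ to thermodynamic control. Cutting at C9 keeps C7′ as a preformed carbinol that is never ionised. 17 is monocyclic and its C8 centre need not be correct: only the epimer with the formyl group cis to the C8′ side chain can close to a cis-fused bicycle, so closure and epimerisation are coupled. The forward steps need silyl removal without acyl loss, enolisation without β-elimination of O1, and an ionic reduction that ionises C9 only.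

**Ring 1 (17 back to 14).** 17 is cut at C9′–C8′ and C7–C8, which leads to the acyclic E-alkene 14: (7S) methoxymethyl ether, (9S) free carbinol, (7′R) silyl ether. Cuts at O1–C7 (benzylic substitution) or O1–C9′ (ether synthesis) would leave the C8–C8′ bond and both ring-fusion centres to be built separately. This cut derives C8′ from C7 inside a chair and removes one ring, two C–C bonds and two stereocentres at once. The three centres left in 14 are isolated from one another and can each be set by a reagent. The forward reaction must ionise the acetal and not the benzylic C–O bonds, keep the C7 aryl group equatorial, and end by ring-bond migration and not hydride shift.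

**Alkene C8=C8′ (14 back to 8 and 13).** The double bond is cut by cross-metathesis into allylic alcohol 8 and silyl ether 13, two vanillin-derived halves of similar size. Carbonyl-addition alternatives at C8–C9 would need an α-aryl-α-alkoxy aldehyde that racemises easily. Metathesis touches no stereocentre and gives the E isomer between two branched carbons. It asks for cross- over homo-coupling of two hindered, allylically oxygenated partners.

**Fragment 8 (8 back to 7, 5, 2, 3, 6 and 1).** 8 comes from 7 by unmasking O9, 7 from alcohol 5 and chloromethyl methyl ether 6, and 5 from aldehyde 2 and allyl ether 3 by cutting C7–C9. A syn-selective asymmetric alkoxyallylboration sets C7 and C9 together. It necessarily leaves its ether on O9 and the free hydroxyl on O7, whereas the cascade needs the acetal on O1 (only from the homoallylic oxygen is the closure 6-endo). A 4-methoxyphenyl ether therefore occupies O9 temporarily. 2 is the tosylate of vanillin 1.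

**Fragment 13 (13 back to 12, 11, 9, 10 and 1).** 13 is the silyl ether of (R)-carbinol 12, obtained by resolution of racemate 11, which comes from pivalate 9 and vinylmagnesium bromide 10 (C7′–C8′ bond). 9 is the pivalate of 1. Resolution is preferred to an asymmetric vinyl transfer because it is the more general operation for aryl vinyl carbinols and spends material at the cheapest point of the route.

## Roads not taken

**Alternative 1:** The cut is C7′–C8′ plus C7–C8 with neither ring in place. Chiral butenolide A1 accepts the lithiated ring B dithiane A2 at C8′, anti to its acetal substituent, and the lactone enolate is trapped at C8 by ring A aldehyde A3 to give the trans,trans lactone A4.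
- Merits: three components and two C–C bonds in one flask, with C8 and C8′ set by an auxiliary. The prenyl ether can be present from the start, because no Lewis acid or carbene follows. In this respect the road is better than the chosen one, which spends two extra operations on telling the phenols apart.
- Weak points: neither benzylic centre is fixed in A4. C7 arises in an aldol with little control and C7′ is a masked ketone. Both rings remain to be made: dithiane hydrolysis beside a prenyl alkene and two electron-rich arenes, ketone reduction, reduction of C9 and C9′ to the diol level, and a twofold cyclodehydration. Those closures pass through benzylic cations, so the aryl configurations become thermodynamic and the acid endangers the prenyl ether. The auxiliary is needed in its less common enantiomeric series.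
- Comparison: the chosen plan sets C7 and C7′ by reagent control and never ionises them, at the price of a less convergent C–C construction.

**Alternative 2:** The cut is C8–C8′ together with a sacrificial C7–C7′ bond. The tethered mixed bis-cinnamate A5, with a threitol unit of the appropriate hand, is irradiated or sensitised to the all-trans head-to-head cyclobutane A6 inside a ten-membered tether ring.
- Merits: the central bond and both ring-fusion centres come from one photochemical step under tether control, after very few steps. The chosen plan cannot match this economy.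
- Weak points: tethered cinnamates usually give the syn head-to-head dimer, not the all-trans one. The prenyl alkene is exposed to sensitised irradiation. The later scission of C7–C7′ with formation of two C–O bonds has no secure basis, since radical cations of 1,2-diarylcyclobutanes tend to revert to alkenes, and it would set C7 and C7′ without control.
- Comparison: the chosen plan is longer but every step belongs to a known reaction type.

**Alternative 3:** The cut is at both aryl–benzylic carbon bonds. The C2-symmetric bis-lactol diacetate A7 is ionised twice by a boron Lewis acid, and arylzinc reagent A8 adds to C7 and C7′ from the convex face to give the bis-silyl ether A9.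
- Merits: it is the shortest road, it uses the symmetry of the core, and the exo selectivity follows from the shape of the cis-fused bicycle. In step count and probably in throughput it is better than the chosen plan.
- Weak points: enantiopure A7 is the only source of chirality and needs its own asymmetric synthesis or a resolution. Once formed, the para-silyloxybenzylic C–O bonds of A9 sit in the Lewis acid and can epimerise by ring opening. Both aryl groups enter identical, so the route ends with diphenol A10 and a statistical mono-alkylation with 23.
- Comparison: the chosen plan offers rings that differ from the outset (ordered prenylation), aryl groups that are electron-poor during every acidic step, and stereocentres from two reagent-controlled operations on simple aldehydes.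

Key step: step 10

## Route

Step 1
Reactants: 1 vanillin (4-hydroxy-3-methoxybenzaldehyde)
Product: 2 4-formyl-2-methoxyphenyl 4-methylbenzenesulfonate
Conditions: TsCl, Et3N, DMAP (cat.), CH2Cl2, 0 °C to rt
Reagents that add atoms: p-toluenesulfonyl chloride, Cc1ccc(cc1)S(Cl)(=O)=O
Why: O-sulfonylation of a phenol; the tosylate makes the para oxygen of ring A an acceptor, survives every later step and is removed last.

Step 2
Reactants: 2 4-formyl-2-methoxyphenyl 4-methylbenzenesulfonate; 3 allyl 4-methoxyphenyl ether
Product: 5 2-methoxy-4-[(1S,2S)-1-hydroxy-2-(4-methoxyphenoxy)but-3-en-1-yl]phenyl 4-methylbenzenesulfonate, via the Z-configured alkoxyallylborane 4 (not isolated)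
Conditions: 3, s-BuLi, THF, −78 °C; (+)-Ipc2BOMe; BF3·OEt2; then 2, −78 °C; HOCH2CH2NH2, rt
Reagents that add atoms: (+)-B-methoxydiisopinocampheylborane (from (−)-α-pinene; supplies boron and the terpene groups of intermediate 4 only, nothing of it remains in 5), COB([C@H]1C[C@H]2C[C@@H]([C@@H]1C)C2(C)C)[C@H]1C[C@H]2C[C@@H]([C@@H]1C)C2(C)C
Why: Brown-type asymmetric γ-alkoxyallylboration; the Z-alkoxyallylborane 4 adds through a closed chair, which makes the C7–C9 relation syn, and the isopinocampheyl groups from (−)-α-pinene direct the allyl unit to the aldehyde face that gives (7S), so C7 and C9 are both set here.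

Step 3
Reactants: 5 2-methoxy-4-[(1S,2S)-1-hydroxy-2-(4-methoxyphenoxy)but-3-en-1-yl]phenyl 4-methylbenzenesulfonate; 6 chloromethyl methyl ether
Product: 7 2-methoxy-4-[(1S,2S)-1-(methoxymethoxy)-2-(4-methoxyphenoxy)but-3-en-1-yl]phenyl 4-methylbenzenesulfonate
Conditions: 6, iPr2NEt, Bu4NI (cat.), CH2Cl2, 0 °C to rt
Reagents that add atoms: none
Why: O-alkylation of the secondary benzylic alcohol by the α-chloro ether; it places the formaldehyde acetal on O1, the homoallylic oxygen required for the later 6-endo closure, and supplies C9′.

Step 4
Reactants: 7 2-methoxy-4-[(1S,2S)-1-(methoxymethoxy)-2-(4-methoxyphenoxy)but-3-en-1-yl]phenyl 4-methylbenzenesulfonate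
Product: 8 2-methoxy-4-[(1S,2S)-2-hydroxy-1-(methoxymethoxy)but-3-en-1-yl]phenyl 4-methylbenzenesulfonate
Conditions: (NH4)2Ce(NO3)6, MeCN/H2O, 0 °C
Reagents that add atoms: none
Why: oxidative dearylation of a 4-methoxyphenyl ether by tetravalent cerium (two-electron oxidation to the quinone level, then hydrolysis); the tosyloxy-substituted ring A is too electron-poor to compete, and the acetal should survive the short contact at 0 °C.

Step 5
Reactants: 1 vanillin (4-hydroxy-3-methoxybenzaldehyde)
Product: 9 4-formyl-2-methoxyphenyl pivalate
Conditions: PivCl, Et3N, DMAP (cat.), CH2Cl2, 0 °C to rt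
Reagents that add atoms: pivaloyl chloride, CC(C)(C)C(Cl)=O
Why: O-acylation of the phenol; the pivalate makes the para oxygen of ring B an acceptor so that the C7′–O bond does not ionise later, and it is the more labile of the two aryl masks.

Step 6
Reactants: 9 4-formyl-2-methoxyphenyl pivalate; 10 vinylmagnesium bromide
Product: 11 rac-4-(1-hydroxyprop-2-en-1-yl)-2-methoxyphenyl pivalate
Conditions: 10, THF, −78 °C; aq. NH4Cl
Reagents that add atoms: none
Why: Grignard 1,2-addition to the aldehyde; at −78 °C the hindered aryl pivalate should not be attacked; C7′ is formed racemic and resolved in step 7.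

Step 7
Reactants: 11 rac-4-(1-hydroxyprop-2-en-1-yl)-2-methoxyphenyl pivalate
Product: 12 4-[(1R)-1-hydroxyprop-2-en-1-yl]-2-methoxyphenyl pivalate
Conditions: Ti(OiPr)4, D-(−)-diisopropyl tartrate, t-BuOOH (0.6 equiv), 4 Å molecular sieves, CH2Cl2, −20 °C
Reagents that add atoms: none
Why: Sharpless kinetic resolution of a secondary allylic alcohol; with the D-tartrate the (S)-enantiomer should be epoxidised faster (to the anti epoxy alcohol), so running past half conversion should leave (R)-12 enantioenriched, and the acceptor aryl group lowers the tendency of the carbinol to ionise on tetravalent titanium.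

Step 8
Reactants: 12 4-[(1R)-1-hydroxyprop-2-en-1-yl]-2-methoxyphenyl pivalate
Product: 13 4-[(1R)-1-(tert-butyldimethylsilyloxy)prop-2-en-1-yl]-2-methoxyphenyl pivalate
Conditions: TBSCl, imidazole, DMF, rt
Reagents that add atoms: tert-butyldimethylsilyl chloride, CC(C)(C)[Si](C)(C)Cl
Why: imidazole-promoted silylation of a secondary alcohol; the silyl ether keeps O2 out of the Lewis acid step and is removable by fluoride beside both aryl masks.

Step 9
Reactants: 8 2-methoxy-4-[(1S,2S)-2-hydroxy-1-(methoxymethoxy)but-3-en-1-yl]phenyl 4-methylbenzenesulfonate; 13 4-[(1R)-1-(tert-butyldimethylsilyloxy)prop-2-en-1-yl]-2-methoxyphenyl pivalate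
Product: 14 (1S,2S,3E,5R)-5-(tert-butyldimethylsilyloxy)-1-(methoxymethoxy)-1-[3-methoxy-4-(tosyloxy)phenyl]-5-[3-methoxy-4-(pivaloyloxy)phenyl]pent-3-en-2-ol, i.e. (7S,9S,7′R)
Conditions: second-generation Hoveyda–Grubbs catalyst [(H2IMes)Cl2Ru=CH(C6H4-2-OiPr)] (cat.), 13 (excess), 1,4-benzoquinone (cat.), CH2Cl2, 40 °C
Reagents that add atoms: none
Why: olefin cross-metathesis; both partners are branched and allylically oxygenated and so homodimerise slowly, the free C9 hydroxyl of 8 assists carbene loading, an excess of 13 drives 8 to the cross product, and a 1,2-disubstituted alkene between two branched carbons should form as the E isomer; no stereocentre is touched.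

Step 10
Reactants: 14 (1S,2S,3E,5R)-5-(tert-butyldimethylsilyloxy)-1-(methoxymethoxy)-1-[3-methoxy-4-(tosyloxy)phenyl]-5-[3-methoxy-4-(pivaloyloxy)phenyl]pent-3-en-2-ol
Product: 17 (2R,3S,4S)-4-{(R)-(tert-butyldimethylsilyloxy)[3-methoxy-4-(pivaloyloxy)phenyl]methyl}-2-[3-methoxy-4-(tosyloxy)phenyl]oxolane-3-carbaldehyde (formyl cis to the C7 aryl group, trans to the C8′ side chain), via the O1 oxocarbenium ion 15 (not isolated), via the oxan-4-yl cation 16 (not isolated)
Conditions: SnCl4, CH2Cl2, −78 to −20 °C; aq. NaHCO3
Reagents that add atoms: none
Why: SnCl4 abstracts methoxide from the methoxymethyl ether to give the formaldehyde-derived oxocarbenium ion 15 on O1, whose carbon C9′ is attacked by alkene carbon C8′ in a 6-endo-trig Prins closure through a chair with the C7 aryl group and the C8′ side chain (E-alkene) equatorial and the C9 hydroxyl (syn diol) axial, giving cation 16. C7 then shifts from C9 to the adjacent cationic C8 with retention, so the six-membered ring contracts to ring 1 and C9 leaves the ring as the formyl group; ring 1 is therefore not closed directly but arises from the 6-endo closure plus 1,2-shift. The closest known reaction type is the Prins–pinacol synthesis of 3-acyltetrahydrofurans from acetals and alkoxymethyl ethers of allylic 1,2-diols, of which the secondary-carbinol variant ends in a formyl group. C8′ is set by C7 through the chair (aryl and side chain trans), with the resident C7′ centre as a spectator; C8 is set by the suprafacial shift, which puts the formyl group cis to the aryl group, and is corrected in step 11. The step needs ionisation at the acetal and not at the benzylic C–O bonds, which the tosylate and pivalate on the para oxygens secure, and it needs ring-bond migration and not hydride shift, which the axial hydroxyl favours because the C9–H bond then lies near the nodal plane of the cation. A [3,3] shift of 15 followed by aldol reclosure would lead to the same constitution.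

Step 11
Reactants: 17 (2R,3S,4S)-4-{(R)-(tert-butyldimethylsilyloxy)[3-methoxy-4-(pivaloyloxy)phenyl]methyl}-2-[3-methoxy-4-(tosyloxy)phenyl]oxolane-3-carbaldehyde
Product: 20 cis-fused lactol (C9 hemiacetal of the furofuran, both anomers; ring A tosylate, ring B pivalate; spatial arrangement at C7, C8, C8′, C7′ as in 21), via the desilylated hydroxy aldehyde 18 (not isolated), via its C8 epimer 19 (not isolated)
Conditions: HF·pyridine, pyridine, THF, 0 °C to rt; then Et3N, CH2Cl2, rt
Reagents that add atoms: none
Why: fluoride cleavage of the benzylic silyl ether gives 18, whose formyl group is trans to the C8′ carbinol side chain and cannot close; amine-mediated enolisation equilibrates C8, and only epimer 19 (formyl cis to the side chain, trans to the aryl group) is drained as the five-membered hemiacetal, so lactol formation fixes C8 in the configuration that the cis ring fusion demands.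

Step 12
Reactants: 20 cis-fused lactol (ring A tosylate, ring B pivalate)
Product: 21 (7R,7′R,8S,8′S)-furofuran, ring A 4-O-tosylate and ring B 4-O-pivalate (2-methoxy-4-[(1R,3aS,4R,6aS)-4-[3-methoxy-4-(pivaloyloxy)phenyl]tetrahydro-1H,3H-furo[3,4-c]furan-1-yl]phenyl 4-methylbenzenesulfonate)
Conditions: Et3SiH, BF3·OEt2, CH2Cl2, −78 to −20 °C
Reagents that add atoms: none
Why: ionic hydrogenation of a lactol; BF3·OEt2 ionises the hemiacetal at C9 and the silane reduces the oxocarbenium ion, C9 becomes CH2, and the benzylic C7–O1 and C7′–O2 bonds, flanked by acceptor-substituted aryl groups, should stay intact.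

Step 13
Reactants: 21 (7R,7′R,8S,8′S)-furofuran, ring A tosylate, ring B pivalate
Product: 22 (7R,7′R,8S,8′S)-furofuran, ring A tosylate, ring B free phenol
Conditions: K2CO3, MeOH, rt
Reagents that add atoms: none
Why: carbonate-mediated methanolysis of an aryl ester; aryl sulfonates need hydroxide and heat, so only ring B should be unmasked.

Step 14
Reactants: 22 (7R,7′R,8S,8′S)-furofuran, ring A tosylate, ring B free phenol; 23 prenyl bromide (1-bromo-3-methylbut-2-ene)
Product: 24 (7R,7′R,8S,8′S)-furofuran, ring A tosylate, ring B prenyl ether
Conditions: 23, K2CO3, acetone, reflux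
Reagents that add atoms: none
Why: Williamson ether synthesis (SN2 of the phenoxide at the primary allylic bromide); only one phenol is free, so no statistical mixture can arise.

Step 15
Reactants: 24 (7R,7′R,8S,8′S)-furofuran, ring A tosylate, ring B prenyl ether
Product: 25 target, 2-methoxy-4-[(1R,3aS,4R,6aS)-4-{3-methoxy-4-[(3-methylbut-2-en-1-yl)oxy]phenyl}tetrahydro-1H,3H-furo[3,4-c]furan-1-yl]phenol
Conditions: KOH, MeOH/H2O, reflux; then HCl to pH 6
Reagents that add atoms: none
Why: alkaline hydrolysis of the aryl sulfonate by attack at sulfur; the furofuran has no base-sensitive site and the prenyl ether is inert to hydroxide.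

## Compound list

1 | vanillin | COc1cc(C=O)ccc1O | starting material
2 | 4-formyl-2-methoxyphenyl 4-methylbenzenesulfonate | COc1cc(C=O)ccc1OS(=O)(=O)c1ccc(C)cc1 | intermediate
3 | allyl 4-methoxyphenyl ether | C=CCOc1ccc(OC)cc1 | starting material
4 | [(Z)-3-(4-methoxyphenoxy)prop-2-en-1-yl]diisopinocampheylborane (terpene groups from (−)-α-pinene) | COc1ccc(O/C=C\CB([C@H]2C[C@H]3C[C@@H]([C@@H]2C)C3(C)C)[C@H]2C[C@H]3C[C@@H]([C@@H]2C)C3(C)C)cc1 | intermediate
5 | 2-methoxy-4-[(1S,2S)-1-hydroxy-2-(4-methoxyphenoxy)but-3-en-1-yl]phenyl 4-methylbenzenesulfonate | COc1cc([C@H](O)[C@@H](Oc2ccc(OC)cc2)C=C)ccc1OS(=O)(=O)c1ccc(C)cc1 | intermediate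
6 | chloromethyl methyl ether | COCCl | starting material
7 | 2-methoxy-4-[(1S,2S)-1-(methoxymethoxy)-2-(4-methoxyphenoxy)but-3-en-1-yl]phenyl 4-methylbenzenesulfonate | COc1cc([C@H](OCOC)[C@@H](Oc2ccc(OC)cc2)C=C)ccc1OS(=O)(=O)c1ccc(C)cc1 | intermediate
8 | 2-methoxy-4-[(1S,2S)-2-hydroxy-1-(methoxymethoxy)but-3-en-1-yl]phenyl 4-methylbenzenesulfonate | COc1cc([C@H](OCOC)[C@@H](O)C=C)ccc1OS(=O)(=O)c1ccc(C)cc1 | intermediate
9 | 4-formyl-2-methoxyphenyl pivalate | COc1cc(C=O)ccc1OC(=O)C(C)(C)C | intermediate
10 | vinylmagnesium bromide | C=C[Mg]Br | starting material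
11 | rac-4-(1-hydroxyprop-2-en-1-yl)-2-methoxyphenyl pivalate | C=CC(O)c1ccc(OC(=O)C(C)(C)C)c(OC)c1 | intermediate
12 | 4-[(1R)-1-hydroxyprop-2-en-1-yl]-2-methoxyphenyl pivalate | C=C[C@@H](O)c1ccc(OC(=O)C(C)(C)C)c(OC)c1 | intermediate
13 | 4-[(1R)-1-(tert-butyldimethylsilyloxy)prop-2-en-1-yl]-2-methoxyphenyl pivalate | C=C[C@@H](O[Si](C)(C)C(C)(C)C)c1ccc(OC(=O)C(C)(C)C)c(OC)c1 | intermediate
14 | (1S,2S,3E,5R)-5-(tert-butyldimethylsilyloxy)-1-(methoxymethoxy)-1-[3-methoxy-4-(tosyloxy)phenyl]-5-[3-methoxy-4-(pivaloyloxy)phenyl]pent-3-en-2-ol | COc1cc([C@H](OCOC)[C@@H](O)/C=C/[C@@H](O[Si](C)(C)C(C)(C)C)c2ccc(OC(=O)C(C)(C)C)c(OC)c2)ccc1OS(=O)(=O)c1ccc(C)cc1 | intermediate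
15 | O1-methylidene oxocarbenium ion derived from 14 | COc1cc([C@H]([O+]=C)[C@@H](O)/C=C/[C@@H](O[Si](C)(C)C(C)(C)C)c2ccc(OC(=O)C(C)(C)C)c(OC)c2)ccc1OS(=O)(=O)c1ccc(C)cc1 | intermediate
16 | 2-aryl-3-hydroxy-5-[aryl(silyloxy)methyl]oxan-4-yl cation (aryl and side chain equatorial, hydroxyl axial) | COc1cc([C@@H]2OC[C@@H]([C@@H](O[Si](C)(C)C(C)(C)C)c3ccc(OC(=O)C(C)(C)C)c(OC)c3)[CH+][C@@H]2O)ccc1OS(=O)(=O)c1ccc(C)cc1 | intermediate
17 | (2R,3S,4S)-4-{(R)-(tert-butyldimethylsilyloxy)[3-methoxy-4-(pivaloyloxy)phenyl]methyl}-2-[3-methoxy-4-(tosyloxy)phenyl]oxolane-3-carbaldehyde | COc1cc([C@@H]2OC[C@@H]([C@@H](O[Si](C)(C)C(C)(C)C)c3ccc(OC(=O)C(C)(C)C)c(OC)c3)[C@@H]2C=O)ccc1OS(=O)(=O)c1ccc(C)cc1 | intermediate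
18 | (2R,3S,4S)-4-{(R)-hydroxy[3-methoxy-4-(pivaloyloxy)phenyl]methyl}-2-[3-methoxy-4-(tosyloxy)phenyl]oxolane-3-carbaldehyde | COc1cc([C@@H]2OC[C@@H]([C@@H](O)c3ccc(OC(=O)C(C)(C)C)c(OC)c3)[C@@H]2C=O)ccc1OS(=O)(=O)c1ccc(C)cc1 | intermediate
19 | (2R,3R,4S)-4-{(R)-hydroxy[3-methoxy-4-(pivaloyloxy)phenyl]methyl}-2-[3-methoxy-4-(tosyloxy)phenyl]oxolane-3-carbaldehyde | COc1cc([C@@H]2OC[C@@H]([C@@H](O)c3ccc(OC(=O)C(C)(C)C)c(OC)c3)[C@H]2C=O)ccc1OS(=O)(=O)c1ccc(C)cc1 | intermediate
20 | cis-fused C9 lactol of the furofuran, ring A tosylate, ring B pivalate (both anomers) | COc1cc([C@@H]2OC[C@@H]3[C@H]2C(O)O[C@H]3c2ccc(OC(=O)C(C)(C)C)c(OC)c2)ccc1OS(=O)(=O)c1ccc(C)cc1 | intermediate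
21 | (7R,7′R,8S,8′S)-furofuran, ring A tosylate, ring B pivalate | COc1cc([C@@H]2OC[C@@H]3[C@H]2CO[C@H]3c2ccc(OC(=O)C(C)(C)C)c(OC)c2)ccc1OS(=O)(=O)c1ccc(C)cc1 | intermediate
22 | (7R,7′R,8S,8′S)-furofuran, ring A tosylate, ring B phenol | COc1cc([C@@H]2OC[C@@H]3[C@H]2CO[C@H]3c2ccc(O)c(OC)c2)ccc1OS(=O)(=O)c1ccc(C)cc1 | intermediate
23 | prenyl bromide | CC(C)=CCBr | starting material
24 | (7R,7′R,8S,8′S)-furofuran, ring A tosylate, ring B prenyl ether | COc1cc([C@@H]2OC[C@@H]3[C@H]2CO[C@H]3c2ccc(OCC=C(C)C)c(OC)c2)ccc1OS(=O)(=O)c1ccc(C)cc1 | intermediate
25 | CNP0185952.2, (7R,7′R,8S,8′S)-furofuran with ring A phenol and ring B prenyl ether | COc1cc([C@@H]2OC[C@@H]3[C@H]2CO[C@H]3c2ccc(OCC=C(C)C)c(OC)c2)ccc1O | target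

## Step count and risks

Total step count: 15. Longest linear sequence: 11 steps from vanillin (steps 1, 2, 3, 4, 9, 10, 11, 12, 13, 14, 15; the ring B branch through steps 5 to 8 is equally long).

**Step 10 (key step).** Several processes could divert it.
- The oxocarbenium ion may collapse onto the free C9 hydroxyl to a 1,3-dioxolane, and a formaldehyde acetal of that kind re-ionises only slowly.
- The alkene is deactivated by two allylic C–O bonds.
- If the [3,3] pathway with aldol reclosure dominates, C7 is re-formed without memory of its configuration.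
- Hydride shift from C9 may compete with ring contraction.

Fallback: setting out from 14, the C9 hydroxyl is silylated (Et3SiCl, imidazole, DMF) to the C9 triethylsilyl ether F1. With the hydroxyl capped, collapse to a dioxolane is hindered. SnCl4 should take F1 through the same Prins closure, with the pinacol shift terminated by loss of the silyl group, and the route is rejoined at 17.

**Step 9 (cross-metathesis).** Two branched, allylically oxygenated partners may couple slowly, so that homodimerisation of 8 and redox isomerisation of its free allylic alcohol by ruthenium hydrides become competitive.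
Fallback: the roles of the partners are reversed. Setting out from 8, silylation (Et3SiCl, imidazole) gives the C9 triethylsilyl ether F2. F2 is cross-metathesised with unprotected carbinol 12 (same catalyst and additive), whose free hydroxyl now provides the reactive partner, to give the C7′ alcohol F3. Silylation of F3 (TBSCl, imidazole) gives the bis-silyl ether F1, and selective methanolysis of the triethylsilyl ether (pyridinium p-toluenesulfonate, MeOH, 0 °C) returns to the route at 14.

**Step 11 (desilylation, epimerisation, lactol closure).** Under base, the C8 enolate may expel O1 from C7 (β-elimination that opens ring 1) instead of reprotonating. Epimerisation may also stay incomplete, or fluoride may remove the pivalate.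
Fallback: setting out from 17, camphorsulfonic acid in MeOH with HC(OMe)3 (rt to 40 °C) removes the silyl group and equilibrates C8 through the enol ether of the dimethyl acetal, with the cis-fused methyl acetal F4 as the sink. No enolate is involved. Et3SiH with BF3·OEt2 reduces F4 directly, and the route is rejoined at 21.

**Step 7 (kinetic resolution).** A monosubstituted alkene is epoxidised slowly, so the rate difference between the enantiomers may be small, and the benzylic allylic carbinol may ionise on tetravalent titanium.
Fallback: enzymatic resolution. Setting out from 11, lipase B from Candida antarctica with vinyl acetate (tert-butyl methyl ether, rt) should acylate the (R)-enantiomer to the (R)-acetate F5, which is separated from the unreacted (S)-alcohol. The same lipase with n-butanol cleaves F5 without touching the aryl pivalate, and the route is rejoined at 12.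

## Further compounds

F1 | step 10 | (1S,2S,3E,5R)-5-(tert-butyldimethylsilyloxy)-1-(methoxymethoxy)-2-(triethylsilyloxy)-1-[3-methoxy-4-(tosyloxy)phenyl]-5-[3-methoxy-4-(pivaloyloxy)phenyl]pent-3-ene | COc1cc([C@H](OCOC)[C@@H](O[Si](CC)(CC)CC)/C=C/[C@@H](O[Si](C)(C)C(C)(C)C)c2ccc(OC(=O)C(C)(C)C)c(OC)c2)ccc1OS(=O)(=O)c1ccc(C)cc1
F2 | step 9 | 2-methoxy-4-[(1S,2S)-1-(methoxymethoxy)-2-(triethylsilyloxy)but-3-en-1-yl]phenyl 4-methylbenzenesulfonate | COc1cc([C@H](OCOC)[C@@H](O[Si](CC)(CC)CC)C=C)ccc1OS(=O)(=O)c1ccc(C)cc1
F3 | step 9 | (1R,2E,4S,5S)-5-(methoxymethoxy)-4-(triethylsilyloxy)-5-[3-methoxy-4-(tosyloxy)phenyl]-1-[3-methoxy-4-(pivaloyloxy)phenyl]pent-2-en-1-ol | COc1cc([C@H](OCOC)[C@@H](O[Si](CC)(CC)CC)/C=C/[C@@H](O)c2ccc(OC(=O)C(C)(C)C)c(OC)c2)ccc1OS(=O)(=O)c1ccc(C)cc1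
F4 | step 11 | cis-fused C9 methyl acetal of the furofuran, ring A tosylate, ring B pivalate (both anomers) | COc1cc([C@@H]2OC[C@@H]3[C@H]2C(OC)O[C@H]3c2ccc(OC(=O)C(C)(C)C)c(OC)c2)ccc1OS(=O)(=O)c1ccc(C)cc1
F5 | step 7 | 4-[(1R)-1-acetoxyprop-2-en-1-yl]-2-methoxyphenyl pivalate | C=C[C@@H](OC(C)=O)c1ccc(OC(=O)C(C)(C)C)c(OC)c1
A1 | alternative 1 | 5-menthyloxyfuran-2(5H)-one (auxiliary of the (1S,2R,5S) series) | O=C1C=C[C@@H](O[C@H]2C[C@@H](C)CC[C@@H]2C(C)C)O1
A2 | alternative 1 | 2-{3-methoxy-4-[(3-methylbut-2-en-1-yl)oxy]phenyl}-1,3-dithiane | COc1cc(C2SCCCS2)ccc1OCC=C(C)C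
A3 | alternative 1 | 3-methoxy-4-(triisopropylsilyloxy)benzaldehyde | COc1cc(C=O)ccc1O[Si](C(C)C)(C(C)C)C(C)C
A4 | alternative 1 | trans,trans-trisubstituted 5-menthyloxybutyrolactone aldol adduct | COc1cc([C@H](O)[C@@H]2C(=O)O[C@H](O[C@H]3C[C@@H](C)CC[C@@H]3C(C)C)[C@H]2C2(c3ccc(OCC=C(C)C)c(OC)c3)SCCCS2)ccc1O[Si](C(C)C)(C(C)C)C(C)C
A5 | alternative 2 | mixed bis-cinnamate on the 2,3-O-isopropylidenethreitol tether (one enantiomer; the SMILES of A5 and A6 omit the configuration of the tether) | CC(=O)Oc1ccc(/C=C/C(=O)OCC2OC(C)(C)OC2COC(=O)/C=C/c3ccc(OCC=C(C)C)c(OC)c3)cc1OC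
A6 | alternative 2 | tethered all-trans head-to-head cyclobutane diester | CC(=O)Oc1ccc([C@H]2[C@@H]3C(=O)OCC4OC(C)(C)OC4COC(=O)[C@H]3[C@@H]2c2ccc(OCC=C(C)C)c(OC)c2)cc1OC
A7 | alternative 3 | cis-3,7-dioxabicyclo[3.3.0]octane-2,6-diyl diacetate (anomers) | CC(=O)OC1OC[C@@H]2[C@H]1COC2OC(C)=O
A8 | alternative 3 | [4-(tert-butyldimethylsilyloxy)-3-methoxyphenyl]zinc bromide | COc1cc([Zn]Br)ccc1O[Si](C)(C)C(C)(C)C
A9 | alternative 3 | bis(tert-butyldimethylsilyl) ether of the unprenylated diphenol | COc1cc([C@@H]2OC[C@@H]3[C@H]2CO[C@H]3c2ccc(O[Si](C)(C)C(C)(C)C)c(OC)c2)ccc1O[Si](C)(C)C(C)(C)C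
A10 | alternative 3 | unprenylated (7R,7′R,8S,8′S)-diphenol | COc1cc([C@@H]2OC[C@@H]3[C@H]2CO[C@H]3c2ccc(O)c(OC)c2)ccc1O
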